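The plan cuts ring A, the N–H indole, at C3–C3a and N1–C2. Bromine on C4, C5 and C6 means that the carbocycle of ring A comes from a 3,4,5-tribromoaryl group whose two ortho carbons are equivalent. C3 carries N1' of ring B in the way the α-carbon of an (indol-1-yl)acetaldehyde does. A single Fischer indolization thus forms both bonds and closes the pyrrole ring of ring A, as one regioisomer, onto a finished ring B. The precursor is the dry, preformed hydrazone of (3,4,5-tribromophenyl)hydrazine and 2-[2,4,6-tribromo-3-(methylthio)indol-1-yl]acetaldehyde. One electrophilic sulfenylation at C2 then completes the target.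

Key step: step 6

Assumption: the SMILES assigns no configuration to the hindered C3–N1' axis and the molecule has no stereocentre, so the route aims at the constitution only and would give the racemate if the axis proves configurationally stable.

Step 1
Reactants: 1 3,4,5-tribromoaniline
Product: 3 (3,4,5-tribromophenyl)hydrazine, via 3,4,5-tribromobenzenediazonium chloride 2 (not isolated)
Conditions: NaNO2, conc. HCl/AcOH, −5 to 0 °C; then SnCl2·2H2O, conc. HCl, 0 °C; aq NaOH, extraction (free base, used promptly)
Reagents that add atoms: sodium nitrite (NaNO2), [Na+].[O-]N=O
Why: Diazotization and reduction of the diazonium salt with divalent tin is the standard way from weakly basic polyhaloanilines to arylhydrazines, and keeping the salt cold and reducing it at once leaves no time for chloride to displace the bromine para to the diazonium group.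

Step 2
Reactants: 4 4,6-dibromo-1H-indole
Product: 5 4,6-dibromo-3-(methylthio)-1H-indole
Conditions: MeSSMe (0.5 equiv), SO2Cl2 (0.5 equiv), CH2Cl2, −20 °C (gives MeSCl); added to 4 in CH2Cl2, −40 → 0 °C; aq NaHCO3
Reagents that add atoms: dimethyl disulfide, CSSC (converted in the flask into methanesulfenyl chloride, CSCl)
Why: Electrophilic aromatic substitution with a sulfenyl chloride takes place at C3', the most nucleophilic carbon of an N–H indole, and one equivalent of reagent at low temperature stops the reaction before C2' is attacked.

Step 3
Reactants: 5 4,6-dibromo-3-(methylthio)-1H-indole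
Product: 6 2,4,6-tribromo-3-(methylthio)-1H-indole
Conditions: NBS (1.0 equiv), dry CH2Cl2, −20 → 0 °C, dark
Reagents that add atoms: N-bromosuccinimide, O=C1CCC(=O)N1Br
Why: In this electrophilic bromination C3' is blocked by sulfur and the benzo ring is deactivated by two bromines, so bromine ends up on C2' (directly or by relay from a bromosulfonium or 3-bromoindolenine species), while the dry, dark, cold medium suppresses oxidation at sulfur and radical attack on the S-methyl group.

Step 4
Reactants: 6 2,4,6-tribromo-3-(methylthio)-1H-indole; 7 bromoacetaldehyde diethyl acetal
Product: 8 2,4,6-tribromo-1-(2,2-diethoxyethyl)-3-(methylthio)indole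
Conditions: Cs2CO3, Bu4NI (cat.), DMF, 80 °C
Reagents that add atoms: none
Why: In this SN2 N-alkylation of the indolide the three bromines make N1'–H acidic enough for Cs2CO3, C-alkylation is excluded because C3' is substituted, and iodide catalysis with moderate heat makes up for the sluggish β,β-dialkoxy bromide.

Step 5
Reactants: 8 2,4,6-tribromo-1-(2,2-diethoxyethyl)-3-(methylthio)indole
Product: 9 2-[2,4,6-tribromo-3-(methylthio)indol-1-yl]acetaldehyde
Conditions: 2 M aq H2SO4, THF, 50 °C; aq NaHCO3; dried by azeotrope with toluene
Reagents that add atoms: water, O
Why: In this acid-catalysed acetal hydrolysis in a halide-free medium the electron-poor ring B resists protonation at C3', so the 2-bromo-3-methylthio pattern should survive, and the aldehyde finds no free nucleophilic indole position with which to condense.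

Step 6
Reactants: 3 (3,4,5-tribromophenyl)hydrazine; 9 2-[2,4,6-tribromo-3-(methylthio)indol-1-yl]acetaldehyde
Product: 11 4,5,6-tribromo-3-[2,4,6-tribromo-3-(methylthio)indol-1-yl]-1H-indole, via arylhydrazone 10 (not isolated)
Conditions: toluene, 4 Å molecular sieves, cat. AcOH, rt; filter, concentrate; then anhydrous ZnBr2 (3 equiv), AcOH, 110 °C, N2
Reagents that add atoms: none
Why: This is a Fischer indole synthesis in which ZnBr2/AcOH tautomerizes hydrazone 10 to the ene-hydrazine, which can form only toward the CH2 that bears N1', and the [3,3]-sigmatropic shift then joins this carbon (future C3) to an ortho carbon of the aryl ring (future C3a). Rearomatization frees the aniline nitrogen, which adds to the C=NH carbon in a 5-exo-trig closure (N1–C2), and the aminal loses ammonia to give the aromatic pyrrole ring of ring A. The closest known cases are Fischer reactions of carbonyl compounds with an α-nitrogen or α-sulfur substituent, where zinc halides serve better than protic acids, which tend to trigger heterolysis of the N–N bond; here the N1' lone pair belongs to the aromatic sextet of a tribrominated indole and is a poor donor, which further disfavours that cleavage. Only regioselectivity is required, and it is secured by the equivalence of the two ortho carbons of the 3,4,5-tribromophenyl group, so that only the 4,5,6-tribromo pattern can arise and no stereocentre is created. Ring B cannot take part because C2' and C3' are substituted, and a dried, preformed hydrazone together with a bromide-only Lewis acid means that neither water nor a foreign halide is on hand to attack the C2'–Br bond. The three bromines slow the sigmatropic step, which is why a temperature near the boiling point of acetic acid is planned.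

Step 7
Reactants: 11 4,5,6-tribromo-3-[2,4,6-tribromo-3-(methylthio)indol-1-yl]-1H-indole
Product: 12 4,5,6-tribromo-2-(methylthio)-3-[2,4,6-tribromo-3-(methylthio)indol-1-yl]-1H-indole (target)
Conditions: MeSSMe (0.55 equiv), SO2Cl2 (0.55 equiv), CH2Cl2, −20 °C (gives MeSCl); added to 11 in CH2Cl2/DMF, 0 °C → rt; aq NaHCO3
Reagents that add atoms: dimethyl disulfide, CSSC (converted in the flask into methanesulfenyl chloride, CSCl)
Why: In this electrophilic sulfenylation of a 3-substituted indole MeSCl attacks the pyrrole ring of ring A, the only π-nucleophile left, either at C2 directly or at C3 followed by a 1,2-shift of sulfur, and loss of HCl restores the indole, while ring B is fully substituted at C2' and C3' and any S- or N-sulfenylation is reversible.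

Compound list
1 | 3,4,5-tribromoaniline | Nc1cc(Br)c(Br)c(Br)c1 | starting material
2 | 3,4,5-tribromobenzenediazonium chloride | N#[N+]c1cc(Br)c(Br)c(Br)c1.[Cl-] | intermediate
3 | (3,4,5-tribromophenyl)hydrazine | NNc1cc(Br)c(Br)c(Br)c1 | intermediate
4 | 4,6-dibromo-1H-indole | Brc1cc(Br)c2cc[nH]c2c1 | starting material
5 | 4,6-dibromo-3-(methylthio)-1H-indole | CSc1c[nH]c2cc(Br)cc(Br)c12 | intermediate
6 | 2,4,6-tribromo-3-(methylthio)-1H-indole | CSc1c(Br)[nH]c2cc(Br)cc(Br)c12 | intermediate
7 | bromoacetaldehyde diethyl acetal | CCOC(CBr)OCC | starting material
8 | 2,4,6-tribromo-1-(2,2-diethoxyethyl)-3-(methylthio)indole | CCOC(Cn1c(Br)c(SC)c2c(Br)cc(Br)cc21)OCC | intermediate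
9 | 2-[2,4,6-tribromo-3-(methylthio)indol-1-yl]acetaldehyde | O=CCn1c(Br)c(SC)c2c(Br)cc(Br)cc21 | intermediate
10 | (E)-(3,4,5-tribromophenyl)hydrazone of aldehyde 9 (E shown; the geometry is of no consequence) | Brc1cc(N/N=C/Cn2c(Br)c(SC)c3c(Br)cc(Br)cc32)cc(Br)c1Br | intermediate
11 | 4,5,6-tribromo-3-[2,4,6-tribromo-3-(methylthio)indol-1-yl]-1H-indole | Brc1cc2[nH]cc(-n3c(Br)c(SC)c4c(Br)cc(Br)cc43)c2c(Br)c1Br | intermediate
12 | 4,5,6-tribromo-2-(methylthio)-3-[2,4,6-tribromo-3-(methylthio)indol-1-yl]-1H-indole | CSc1[nH]c2cc(Br)c(Br)c(Br)c2c1-n1c(Br)c(SC)c2c(Br)cc(Br)cc21 | target

Total step count: 7. Longest linear sequence: 6 steps (4 → 5 → 6 → 8 → 9 → 11 → 12); step 1 runs in parallel.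

Steps most likely to fail

Step 6.
- **Risk:** Heterolysis of the N–N bond in the activated ene-hydrazine may outrun the [3,3] shift, which is slowed by three bromines and by crowding next to the C–Br bond that becomes C4–Br. Long heating in acid may also erode the halogen and sulfur substituents of ring B or expel ring B from the hydrazone.
- **Fallback:** The sigmatropic route is replaced by a palladium-catalysed annulation that makes the same two bonds without acid and without an N–N bond. It sets out from 1. This is mono-iodinated ortho to nitrogen (NIS, cat. TFA, MeCN, 0 °C; the para position is blocked and both ortho positions are equivalent) to give 3,4,5-tribromo-2-iodoaniline F1. This aniline is heated with aldehyde 9, Pd(OAc)2 (cat.) and DABCO in DMF at about 85 °C. Enamine formation sets N1–C2, zerovalent palladium inserts into the C–I bond first, and an intramolecular Heck reaction sets C3–C3a. Ligand-free conditions of this kind are not expected to activate aryl bromides. The fallback comes back to the route at 11.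

Step 7.
- **Risk:** Attack of the sulfur electrophile on the deactivated and crowded pyrrole ring of ring A may be too slow, so that the reagent is consumed by unproductive sulfenylation at sulfur or nitrogen.
- **Fallback:** The new approach does not depend on π-nucleophilicity and sets out from 11. C–H borylation with [Ir(OMe)(cod)]2 (cat.), 4,4'-di-tert-butyl-2,2'-bipyridine and B2pin2 in THF at 60–80 °C is steered by sterics and C–H acidity. It should select C2–H next to N1–H, because C7–H, C5'–H and C7'–H each sit beside a bromine or between two substituents, and aryl bromides are tolerated. This gives the 2-(pinacolboryl) derivative of 11 F2. Copper-catalysed deborylative thiolation of this boronate with S-methyl methanethiosulfonate (CuSO4 cat., 1,10-phenanthroline, CsF, MeOH, 50 °C) then installs SMe at C2. The fallback comes back to the route at 12.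

Step 4.
- **Risk:** Substitution by a weakly nucleophilic indolide flanked by C2'–Br on a hindered β,β-dialkoxy bromide may be slow enough for base-induced elimination of the alkylating agent to win.
- **Fallback:** The aldehyde is reached from the ester oxidation level, setting out from 6. Alkylation with the far more reactive ethyl bromoacetate (K2CO3, DMF, rt) gives ethyl 2-[2,4,6-tribromo-3-(methylthio)indol-1-yl]acetate F3. Partial reduction of this ester with i-Bu2AlH (1.1 equiv, CH2Cl2, −78 °C, tartrate work-up) spares the aryl bromides and the thioether. The fallback comes back to the route at 9, so that steps 4 and 5 and their acid treatment are both bypassed.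

Further compounds
F1 | step 6 | 3,4,5-tribromo-2-iodoaniline | Nc1cc(Br)c(Br)c(Br)c1I
F2 | step 7 | 4,5,6-tribromo-2-(4,4,5,5-tetramethyl-1,3,2-dioxaborolan-2-yl)-3-[2,4,6-tribromo-3-(methylthio)indol-1-yl]-1H-indole | CC1(C)OB(OC1(C)C)c1[nH]c2cc(Br)c(Br)c(Br)c2c1-n1c(Br)c(SC)c2c(Br)cc(Br)cc21
F3 | step 4 | ethyl 2-[2,4,6-tribromo-3-(methylthio)indol-1-yl]acetate | CCOC(=O)Cn1c(Br)c(SC)c2c(Br)cc(Br)cc21
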